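**Retrosynthetic overview**

1. The target is the isoferulate of 4β,6β-dihydroxyeudesmane; the cinnamate is built last on the C6 oxygen by Horner–Wadsworth–Emmons olefination of a C6 phosphonoacetate with isovanillin, so the phenol needs no protection.
2. The 4β,6β-diol comes from a trans-fused 4-silyloxy-eudesm-7-en-6-one by hydrogenation (sets C7) and hydride reduction from the α face (sets C6).
3. That enone is folded in one pot from an acyclic (E)-keto-enal: ring A closes first (C5–C10, Michael addition), ring B second (C7–C8, aldol condensation).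
4. Enabling feature: the oxygen-bearing ring B carbon C6, taken as a ketone, makes both of its neighbours C5 and C7 nucleophilic, and C8–C9–C10, taken as an enal, is the matching 1,3-dielectrophile (C10 = β-carbon that becomes the methyl-bearing ring-fusion atom, C8 = carbonyl lost as water); C1–C3 tether C10 to C4.
5. The keto-enal comes from the symmetric diol made by double carboalumination of hepta-1,6-diyne; C4 is set by Sharpless epoxidation and hydride opening, the isobutyl ketone by Grignard addition and oxidation.

Key step: step 10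

Remark: eudesmane numbering is used for the ring compounds (C4 = methyl carbinol, C5 and C10 = ring fusion, C6 = ester carbinol, C7 = isopropyl-bearing carbon; the C10 methyl is β). Hepta-1,6-diyne, isobutylmagnesium bromide, (diethoxyphosphoryl)acetic acid and isovanillin are assumed to be commercial.

Step 1
Reactants: 1 hepta-1,6-diyne
Product: 2 (2E,7E)-3,7-dimethylnona-2,7-diene-1,9-diol
Conditions: AlMe3 (5 equiv), Cp2ZrCl2 (0.5 equiv), CH2Cl2, 23 °C; then n-BuLi, THF, −78 °C; (CH2O)n, −78 to 23 °C; aqueous work-up
Reagents that add atoms: trimethylaluminium, C[Al](C)C; formaldehyde (as paraformaldehyde), C=O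
Why: Zirconium-catalysed Negishi carboalumination adds CH3 and Al syn across each terminal alkyne with CH3 on the internal carbon, and formaldehyde capture of the alkenylalanate should give both (E)-trisubstituted allylic alcohols at once.

Step 2
Reactants: 2 (2E,7E)-3,7-dimethylnona-2,7-diene-1,9-diol
Product: 3 (2E,7E)-9-[(4-methoxybenzyl)oxy]-3,7-dimethylnona-2,7-dien-1-ol
Conditions: NaH (1.0 equiv), THF/DMF, 0 °C; 4-methoxybenzyl chloride (1.0 equiv), Bu4NI (catalytic), 0 to 23 °C
Reagents that add atoms: 4-methoxybenzyl chloride, COc1ccc(CCl)cc1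
Why: Williamson etherification with one equivalent of alkoxide protects one of the two identical termini statistically, the unreacted diol and the bis-ether being separated and the diol recycled.

Step 3
Reactants: 3 (2E,7E)-9-[(4-methoxybenzyl)oxy]-3,7-dimethylnona-2,7-dien-1-ol
Product: 4 [(2S,3S)-3-{(4E)-6-[(4-methoxybenzyl)oxy]-4-methylhex-4-en-1-yl}-3-methyloxiran-2-yl]methanol
Conditions: Ti(OiPr)4 (10 mol %), L-(+)-diethyl tartrate (12 mol %), t-BuOOH, 4 Å molecular sieves, CH2Cl2, −20 °C
Reagents that add atoms: tert-butyl hydroperoxide, CC(C)(C)OO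
Why: Sharpless asymmetric epoxidation acts only on the free allylic alcohol, and with L-(+)-diethyl tartrate oxygen should be delivered to the face that gives the (2S,3S)-epoxide (as with geraniol), which fixes the future C4.

Step 4
Reactants: 4 [(2S,3S)-3-{(4E)-6-[(4-methoxybenzyl)oxy]-4-methylhex-4-en-1-yl}-3-methyloxiran-2-yl]methanol
Product: 5 (3S,7E)-9-[(4-methoxybenzyl)oxy]-3,7-dimethylnon-7-ene-1,3-diol
Conditions: NaAlH2(OCH2CH2OMe)2, THF, 0 °C
Reagents that add atoms: none
Why: Hydroxyl-directed hydride delivery opens the 2,3-epoxy alcohol at C2 (regioselective reduction to the 1,3-diol), so the tertiary C–O stereocentre is retained.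

Step 5
Reactants: 5 (3S,7E)-9-[(4-methoxybenzyl)oxy]-3,7-dimethylnon-7-ene-1,3-diol
Product: 6 (3S,7E)-3-hydroxy-9-[(4-methoxybenzyl)oxy]-3,7-dimethylnon-7-enal
Conditions: TEMPO (10 mol %), PhI(OAc)2 (1.1 equiv), CH2Cl2, 23 °C
Reagents that add atoms: none
Why: Oxoammonium (TEMPO) oxidation takes the primary alcohol to the aldehyde and cannot oxidise the tertiary alcohol.

Step 6
Reactants: 6 (3S,7E)-3-hydroxy-9-[(4-methoxybenzyl)oxy]-3,7-dimethylnon-7-enal; 7 isobutylmagnesium bromide
Product: 8 (6S,10E)-12-[(4-methoxybenzyl)oxy]-2,6,10-trimethyldodec-10-ene-4,6-diol (both C4 epimers)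
Conditions: 7 (2.5 equiv), THF, −78 to 0 °C; aqueous NH4Cl
Reagents that add atoms: none
Why: Grignard addition to the aldehyde (the first equivalent deprotonates the tertiary alcohol) installs the isobutyl group, and the new carbinol centre is left uncontrolled because it is oxidised in the next step.

Step 7
Reactants: 8 (6S,10E)-12-[(4-methoxybenzyl)oxy]-2,6,10-trimethyldodec-10-ene-4,6-diol
Product: 9 (6S,10E)-6-hydroxy-12-[(4-methoxybenzyl)oxy]-2,6,10-trimethyldodec-10-en-4-one
Conditions: Dess–Martin periodinane, NaHCO3, CH2Cl2, 0 to 23 °C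
Reagents that add atoms: none
Why: Dess–Martin oxidation converts the secondary alcohol to the ketone under buffered, non-basic conditions that should spare the β-hydroxy ketone from retro-aldol cleavage.

Step 8
Reactants: 9 (6S,10E)-6-hydroxy-12-[(4-methoxybenzyl)oxy]-2,6,10-trimethyldodec-10-en-4-one
Product: 10 (6S,10E)-12-[(4-methoxybenzyl)oxy]-2,6,10-trimethyl-6-[(triethylsilyl)oxy]dodec-10-en-4-one
Conditions: TESOTf, 2,6-lutidine, CH2Cl2, −78 °C
Reagents that add atoms: triethylsilyl trifluoromethanesulfonate, CC[Si](CC)(CC)OS(=O)(=O)C(F)(F)F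
Why: Silylation with a silyl triflate and a hindered pyridine base is the standard way to protect a tertiary alcohol, and the ether masks it against retro-aldol and oxa-Michael pathways in the key step.

Step 9
Reactants: 10 (6S,10E)-12-[(4-methoxybenzyl)oxy]-2,6,10-trimethyl-6-[(triethylsilyl)oxy]dodec-10-en-4-one
Product: 12 (2E,7S)-3,7,11-trimethyl-9-oxo-7-[(triethylsilyl)oxy]dodec-2-enal, via allylic alcohol 11 (not isolated)
Conditions: DDQ (1.3 equiv), CH2Cl2/pH 7 buffer, 0 °C; filtration; then MnO2, CH2Cl2, 23 °C
Reagents that add atoms: none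
Why: Oxidative cleavage of the 4-methoxybenzyl ether by DDQ is followed by MnO2 oxidation, which is selective for the allylic alcohol and should keep the (E)-geometry of the enal.

Step 10
Reactants: 12 (2E,7S)-3,7,11-trimethyl-9-oxo-7-[(triethylsilyl)oxy]dodec-2-enal
Product: 14 (4S,5R,10R)-4-[(triethylsilyl)oxy]eudesm-7-en-6-one, via keto aldehyde 13 (not isolated)
Conditions: (S)-α,α-diphenylprolinol trimethylsilyl ether (20 mol %), PhCO2H (20 mol %), toluene (0.05 M), 23 to 40 °C until 12 is consumed; then pyrrolidine (30 mol %), AcOH (30 mol %), 50 °C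
Reagents that add atoms: none
Why: Proposed new method: the amine condenses with the enal to an (E)-iminium ion whose β-carbon C10 is attacked by the acid-generated C5 enol of the C6 ketone (Michael addition, 6-exo-trig closure of ring A, hydrolysis giving 13), after which the C7 enol adds to the C8 iminium ion or aldehyde and amine or water is eliminated (6-exo-trig aldol condensation closing ring B as the enone). The closest known reaction types are the diarylprolinol silyl ether catalysed Michael addition of carbon nucleophiles to β,β-disubstituted enals that sets quaternary centres, and the amine-catalysed Michael/aldol condensation (Robinson-type annulation) of 1,5-keto aldehydes; not yet shown is an unactivated, hindered ketone as the tethered donor. C10 is controlled by the catalyst, whose CPh2(OSiMe3) group shields one face of the s-trans (E)-iminium ion so that the tethered enol adds to the open face, which for the (S)-amine gives (10R); a chair transition state with the C4 methyl and the iminium-bearing branch equatorial and OSiEt3 axial fits this, whereas the C10 epimer would need attack on the shielded face or reaction through the (Z)-iminium ion, whose chair suffers allylic 1,3-strain or a 1,3-diaxial pair of methyl groups. C5 is set in the same chair with the enol carbon C6 equatorial (H-5 anti to the C10 methyl, trans ring fusion) and stays correctable because it is α to the ketone. The step needs regioselectivity between the two α-positions of the ketone and Michael addition before aldol, both secured by ring size: only C5 can reach C10 and only C7 can reach C8 through six-membered transition states, while the silyl ether prevents retro-aldol cleavage and oxa-Michael addition of the tertiary oxygen.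

Step 11
Reactants: 14 (4S,5R,10R)-4-[(triethylsilyl)oxy]eudesm-7-en-6-one
Product: 15 (4S,5R,7S,10R)-4-[(triethylsilyl)oxy]eudesman-6-one
Conditions: H2 (1–3 atm), Pd/C (10 wt %), EtOAc, 23 °C
Reagents that add atoms: none
Why: Heterogeneous hydrogenation should add H2 to the C7=C8 enone bond from the α face, opposite the axial C10 methyl and C4 silyloxy groups, giving the 7β (equatorial) isopropyl group, which is also the thermodynamic epimer α to the ketone.

Step 12
Reactants: 15 (4S,5R,7S,10R)-4-[(triethylsilyl)oxy]eudesman-6-one
Product: 17 (4S,5S,6R,7S,10R)-eudesmane-4,6-diol, via silyl ether alcohol 16 (not isolated)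
Conditions: LiAlH4, THF, −78 to 0 °C; aqueous NaOH work-up; then HF·pyridine, THF, 0 to 23 °C
Reagents that add atoms: none
Why: Hydride reduction should occur by equatorial attack from the α face because the axial β trajectory is blocked by the syn-axial C10 methyl and C4 silyloxy groups (the behaviour of 6-oxo steroids), giving the axial 6β-alcohol, and fluoride desilylation then frees the tertiary alcohol.

Step 13
Reactants: 17 (4S,5S,6R,7S,10R)-eudesmane-4,6-diol; 18 (diethoxyphosphoryl)acetic acid
Product: 19 (4S,5S,6R,7S,10R)-4-hydroxyeudesman-6-yl (diethoxyphosphoryl)acetate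
Conditions: DCC (1.5 equiv), DMAP (0.2 equiv), CH2Cl2, 0 to 23 °C
Reagents that add atoms: none
Why: Steglich esterification with the small phosphonoacetic acid should acylate the secondary 6β-hydroxyl only, the tertiary C4 hydroxyl being unreactive under these conditions.

Step 14
Reactants: 19 (4S,5S,6R,7S,10R)-4-hydroxyeudesman-6-yl (diethoxyphosphoryl)acetate; 20 isovanillin (3-hydroxy-4-methoxybenzaldehyde)
Product: 21 (4S,5S,6R,7S,10R)-4-hydroxyeudesman-6-yl (2E)-3-(3-hydroxy-4-methoxyphenyl)prop-2-enoate (target, CNP0291757.1)
Conditions: LiCl (3 equiv), DBU (2.5 equiv), MeCN, 0 to 23 °C; aqueous NH4Cl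
Reagents that add atoms: none
Why: Horner–Wadsworth–Emmons olefination under Masamune–Roush conditions should give the (E)-cinnamate, and because the phenol of isovanillin is meta to the formyl group its phenoxide does not deactivate the aldehyde.

**Compound list**

1 | hepta-1,6-diyne | C#CCCCC#C | starting material
2 | (2E,7E)-3,7-dimethylnona-2,7-diene-1,9-diol | OC/C=C(\C)CCC/C(C)=C/CO | intermediate
3 | (2E,7E)-9-[(4-methoxybenzyl)oxy]-3,7-dimethylnona-2,7-dien-1-ol | COc1ccc(COC/C=C(\C)CCC/C(C)=C/CO)cc1 | intermediate
4 | [(2S,3S)-3-{(4E)-6-[(4-methoxybenzyl)oxy]-4-methylhex-4-en-1-yl}-3-methyloxiran-2-yl]methanol | OC[C@@H]1O[C@@]1(C)CCC/C(C)=C/COCc1ccc(OC)cc1 | intermediate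
5 | (3S,7E)-9-[(4-methoxybenzyl)oxy]-3,7-dimethylnon-7-ene-1,3-diol | OCC[C@@](C)(O)CCC/C(C)=C/COCc1ccc(OC)cc1 | intermediate
6 | (3S,7E)-3-hydroxy-9-[(4-methoxybenzyl)oxy]-3,7-dimethylnon-7-enal | O=CC[C@@](C)(O)CCC/C(C)=C/COCc1ccc(OC)cc1 | intermediate
7 | isobutylmagnesium bromide | CC(C)C[Mg]Br | starting material
8 | (6S,10E)-12-[(4-methoxybenzyl)oxy]-2,6,10-trimethyldodec-10-ene-4,6-diol (both C4 epimers) | CC(C)CC(O)C[C@@](C)(O)CCC/C(C)=C/COCc1ccc(OC)cc1 | intermediate
9 | (6S,10E)-6-hydroxy-12-[(4-methoxybenzyl)oxy]-2,6,10-trimethyldodec-10-en-4-one | CC(C)CC(=O)C[C@@](C)(O)CCC/C(C)=C/COCc1ccc(OC)cc1 | intermediate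
10 | (6S,10E)-12-[(4-methoxybenzyl)oxy]-2,6,10-trimethyl-6-[(triethylsilyl)oxy]dodec-10-en-4-one | CC(C)CC(=O)C[C@@](C)(O[Si](CC)(CC)CC)CCC/C(C)=C/COCc1ccc(OC)cc1 | intermediate
11 | (6S,10E)-12-hydroxy-2,6,10-trimethyl-6-[(triethylsilyl)oxy]dodec-10-en-4-one | CC(C)CC(=O)C[C@@](C)(O[Si](CC)(CC)CC)CCC/C(C)=C/CO | intermediate
12 | (2E,7S)-3,7,11-trimethyl-9-oxo-7-[(triethylsilyl)oxy]dodec-2-enal | CC(C)CC(=O)C[C@@](C)(O[Si](CC)(CC)CC)CCC/C(C)=C/C=O | intermediate
13 | 2-[(1R,2R,3S)-1,3-dimethyl-2-(3-methylbutanoyl)-3-[(triethylsilyl)oxy]cyclohexyl]acetaldehyde | O=CC[C@@]1(C)CCC[C@](C)(O[Si](CC)(CC)CC)[C@@H]1C(=O)CC(C)C | intermediate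
14 | (4S,5R,10R)-4-[(triethylsilyl)oxy]eudesm-7-en-6-one (trans-fused; 4β-OSiEt3, 5α-H, 10β-CH3) | O=C1[C@@H]2[C@](C)(CCC[C@]2(C)O[Si](CC)(CC)CC)CC=C1C(C)C | intermediate
15 | (4S,5R,7S,10R)-4-[(triethylsilyl)oxy]eudesman-6-one (7β-isopropyl) | O=C1[C@@H]2[C@](C)(CCC[C@]2(C)O[Si](CC)(CC)CC)CC[C@H]1C(C)C | intermediate
16 | (4S,5S,6R,7S,10R)-4-[(triethylsilyl)oxy]eudesman-6-ol (6β-OH) | O[C@H]1[C@@H]2[C@](C)(CCC[C@]2(C)O[Si](CC)(CC)CC)CC[C@H]1C(C)C | intermediate
17 | (4S,5S,6R,7S,10R)-eudesmane-4,6-diol (4β,6β-diol) | O[C@H]1[C@@H]2[C@](C)(CCC[C@]2(C)O)CC[C@H]1C(C)C | intermediate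
18 | (diethoxyphosphoryl)acetic acid | CCOP(=O)(CC(=O)O)OCC | starting material
19 | (4S,5S,6R,7S,10R)-4-hydroxyeudesman-6-yl (diethoxyphosphoryl)acetate | CCOP(=O)(OCC)CC(=O)O[C@H]1[C@@H]2[C@](C)(CCC[C@]2(C)O)CC[C@H]1C(C)C | intermediate
20 | isovanillin (3-hydroxy-4-methoxybenzaldehyde) | COc1ccc(C=O)cc1O | starting material
21 | (4S,5S,6R,7S,10R)-4-hydroxyeudesman-6-yl (2E)-3-(3-hydroxy-4-methoxyphenyl)prop-2-enoate | COc1ccc(/C=C/C(=O)O[C@H]2[C@@H]3[C@](C)(CCC[C@]3(C)O)CC[C@H]2C(C)C)cc1O | target

**Totals**

Total step count: 14. Longest linear sequence: 14 steps (hepta-1,6-diyne 1 to target 21).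

**Steps most likely to fail**

Step 10 (proposed new method). The hindered C5 enol may add too slowly, so that dienamine side reactions of the enal take over. Face selection at the iminium ion (C10 against the existing C4 centre) or the ring-fusion geometry at C5 may also be poor. The fallback gives up the one-pot, catalyst-controlled cascade for two separate, substrate-controlled ring closures with purification between them, using known chemistry only. It sets out from 12: ring A is closed by a Stork-type enamine Michael addition with stoichiometric pyrrolidine and acetic acid (MeCN, 23 °C, then aqueous hydrolysis). Keto aldehyde 13 is isolated and its diastereomers are separated by chromatography. Ring B is then closed by a classical aldol condensation (piperidinium acetate, toluene, reflux with removal of water), and the route is rejoined at 14. No compound outside the list is made (F0).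

Step 12. Hydride delivery to the hindered C6 ketone may show poor facial selectivity (formation of the equatorial 6α-alcohol) or stall. The fallback replaces steric control by chelation control. It sets out from 15, which is first desilylated with HF·pyridine to (4S,5R,7S,10R)-4-hydroxyeudesman-6-one F1. A Narasaka–Prasad reduction (Et2BOMe, NaBH4, THF/MeOH, −78 °C) then ties the 4β-oxygen and the ketone into a boron chelate on the β face, so external hydride should enter from the α face and give the syn 4β,6β-diol. The route is rejoined at 17.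

Step 13. Acylation of the axial 6β-hydroxyl, which is 1,3-diaxial to the C10 methyl and the C4 hydroxyl, may be slow, with N-acylurea formation consuming the activated acid. The fallback changes both the acyl-transfer reagent and the way the C=C bond is made. It sets out from 17, which is heated with Meldrum's acid (toluene, 90–100 °C, uncatalysed acyl transfer that tolerates hindered alcohols) to give 3-{[(4S,5S,6R,7S,10R)-4-hydroxyeudesman-6-yl]oxy}-3-oxopropanoic acid F2. Knoevenagel–Doebner condensation of this half ester with isovanillin 20 (pyridine, catalytic piperidine, 80 °C, with loss of CO2) should give the (E)-cinnamate directly. The route is rejoined at 21, bypassing 19.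

**Further compounds**

F0 | step 10 | none | none
F1 | step 12 | (4S,5R,7S,10R)-4-hydroxyeudesman-6-one | O=C1[C@@H]2[C@](C)(CCC[C@]2(C)O)CC[C@H]1C(C)C
F2 | step 13 | 3-{[(4S,5S,6R,7S,10R)-4-hydroxyeudesman-6-yl]oxy}-3-oxopropanoic acid | OC(=O)CC(=O)O[C@H]1[C@@H]2[C@](C)(CCC[C@]2(C)O)CC[C@H]1C(C)C
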